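**Retrosynthetic overview**

1. Andavadoic acid ⇐ racemic trans methyl ester; an esterase-mediated kinetic resolution doubles as the ester hydrolysis.
2. The 1,2-dioxolane (the only ring, formed late) ⇐ [3+2] annulation of a peroxycarbenium ion (C5 plus O–O) with methyl 3-methylbut-3-enoate (C4, C3); this forms C4–C5 and C3–O.
3. Peroxycarbenium precursor ⇐ silyl monoperoxyketal ⇐ key step: hydrogen-atom transfer from the hydride made from Co(thd)2 and Et3SiH to a ketone silyl enol ether, then capture of O2 by the tertiary α-siloxy radical (C5–O and the O–O unit come from this radical step).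
4. Silyl enol ether ⇐ 12-phenyldodecan-2-one ⇐ radical conjugate addition of an 8-phenyloctylboron reagent to methyl vinyl ketone ⇐ 8-phenyloct-1-ene ⇐ octa-1,7-diene + bromobenzene (B-alkyl Suzuki).
5. Stereochemistry: no step controls it by design. The C3/C5 relative configuration comes from separating the two annulation diastereomers (about 1:1) and the absolute configuration from the resolution, so at most about a quarter of the annulation product can end as target without recycling.

Assumption: "trans" and "cis" refer to the two ring methyl groups (the target is the trans, 3R,5S isomer). The esterase in step 6 is taken to hydrolyse the (3R,5S)-ester of the racemate faster; this is untested and must be checked on first use.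

**Route**

Step 1
Reactants: 1 octa-1,7-diene; 2 bromobenzene
Product: 4 8-phenyloct-1-ene, via alkylborane 3 (not isolated)
Conditions: 1 (3 equiv), 9-BBN, THF, 0 °C to rt; then 2, Pd(dppf)Cl2 (3 mol %), aq NaOH, THF, 65 °C
Reagents that add atoms: none
Why: Mono-hydroboration of the excess diene puts boron on a terminal carbon, and the primary alkylborane 3 couples with the aryl bromide (B-alkyl Suzuki–Miyaura reaction) while the second terminal alkene survives; no stereocentre is formed.

Step 2
Reactants: 4 8-phenyloct-1-ene; 5 but-3-en-2-one (methyl vinyl ketone)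
Product: 7 12-phenyldodecan-2-one, via alkylcatecholborane 6 (not isolated)
Conditions: catecholborane (2 equiv), Me2NC(O)Me (10 mol %), CH2Cl2, 40 °C; MeOH (destroys excess borane); then 5 (3 equiv), DMPU, H2O, air (O2 initiation), 0 °C to rt
Reagents that add atoms: none
Why: Amide-catalysed anti-Markovnikov hydroboration gives 6, and oxygen-initiated homolytic substitution at boron releases the primary alkyl group as a radical that adds to the enone in a chain process (radical conjugate addition of a B-alkylcatecholborane), water freeing the methyl ketone; no stereocentre is formed.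

Step 3
Reactants: 7 12-phenyldodecan-2-one
Product: 9 triethyl[(12-phenyldodec-1-en-2-yl)oxy]silane, via lithium enolate 8 (not isolated)
Conditions: LiN(iPr)2, THF, −78 °C; Et3SiCl, −78 °C to 0 °C
Reagents that add atoms: chlorotriethylsilane CC[Si](Cl)(CC)CC
Why: Kinetic deprotonation at the methyl group gives enolate 8, which is O-silylated (silyl enol ether formation); either enol ether regioisomer would serve because both give the same C2 radical in step 4, and no stereocentre is formed.

Step 4 (key step)
Reactants: 9 triethyl[(12-phenyldodec-1-en-2-yl)oxy]silane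
Product: 11 triethyl{[12-phenyl-2-(triethylsilyloxy)dodecan-2-yl]peroxy}silane (racemic), via tertiary α-siloxyalkyl radical 10 (not isolated)
Conditions: Co(thd)2 (10 mol %; thd = 2,2,6,6-tetramethylheptane-3,5-dionate), Et3SiH (2.5 equiv), O2 (1 atm), t-BuOOH (cat.), ClCH2CH2Cl, rt
Reagents that add atoms: dioxygen O=O; triethylsilane CC[SiH](CC)CC
Why: Hydrogen-atom transfer from the hydride formed from Co(thd)2 and Et3SiH to the terminal CH2 of the electron-rich enol ether gives radical 10, which captures O2 to make the C–O bond that becomes C5–O of the target, and the peroxide is then silylated by Et3SiH (Isayama–Mukaiyama silylperoxidation, applied to a silyl enol ether so that the peroxide sits at the ketone oxidation level); the ketal carbon is racemic, which does not matter because it is planarised in step 5.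

Step 5
Reactants: 11 triethyl{[12-phenyl-2-(triethylsilyloxy)dodecan-2-yl]peroxy}silane; 12 methyl 3-methylbut-3-enoate
Product: 14 methyl 2-[(3R*,5S*)-3,5-dimethyl-5-(10-phenyldecyl)-1,2-dioxolan-3-yl]acetate (racemic trans ester), via peroxycarbenium ion 13 (not isolated)
Conditions: 12 (4 equiv), SnCl4 (1.2 equiv), CH2Cl2, −78 °C to −40 °C; aq NaHCO3; chromatography
Reagents that add atoms: none
Why: The Lewis acid ionises the siloxy group to ion 13, the 1,1-disubstituted alkene adds through its CH2 terminus and the silylperoxy oxygen closes the ring with loss of its silyl group (peroxycarbenium–alkene [3+2] annulation); C3 and C5 both form here without facial control (trans:cis about 1:1), and the racemic trans ester 14 is isolated by chromatography from its cis (3R*,5R*) diastereomer, which is set aside (in principle it can be re-equilibrated at C3 by base through retro-oxa-Michael/oxa-Michael addition and chromatographed again).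

Step 6
Reactants: 14 methyl 2-[(3R*,5S*)-3,5-dimethyl-5-(10-phenyldecyl)-1,2-dioxolan-3-yl]acetate (racemic trans ester)
Product: 15 andavadoic acid (2-[(3R,5S)-3,5-dimethyl-5-(10-phenyldecyl)-1,2-dioxolan-3-yl]acetic acid)
Conditions: pig liver esterase, 0.1 M phosphate buffer pH 7.5, acetone (10% v/v), 25 °C, pH-stat, stop near 45% conversion; extraction of the acid into aq NaHCO3, then acidification
Reagents that add atoms: water O
Why: Enzymatic kinetic resolution by ester hydrolysis, in which the esterase is expected to discriminate the quaternary C3 (the same C(CH3)(O)(CH2)CH2CO2Me pattern it desymmetrises in 3-hydroxy-3-methylglutarate diesters) so that only the (3R,5S) enantiomer of 14 is hydrolysed, fixing the absolute configuration of both centres at a maximum yield of 50%; the neutral buffer leaves the peroxide and the base-sensitive β-peroxy ester intact.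

**Compound list**

1 | octa-1,7-diene | C=CCCCCC=C | starting material
2 | bromobenzene | Brc1ccccc1 | starting material
3 | 9-(oct-7-en-1-yl)-9-borabicyclo[3.3.1]nonane | C=CCCCCCCB1C2CCCC1CCC2 | intermediate
4 | 8-phenyloct-1-ene | C=CCCCCCCc1ccccc1 | intermediate
5 | but-3-en-2-one (methyl vinyl ketone) | CC(=O)C=C | starting material
6 | 2-(8-phenyloctyl)-1,3,2-benzodioxaborole | c1ccc(cc1)CCCCCCCCB1Oc2ccccc2O1 | intermediate
7 | 12-phenyldodecan-2-one | CC(=O)CCCCCCCCCCc1ccccc1 | intermediate
8 | lithium 12-phenyldodec-1-en-2-olate | [Li+].[O-]C(=C)CCCCCCCCCCc1ccccc1 | intermediate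
9 | triethyl[(12-phenyldodec-1-en-2-yl)oxy]silane | C=C(O[Si](CC)(CC)CC)CCCCCCCCCCc1ccccc1 | intermediate
10 | 12-phenyl-2-[(triethylsilyl)oxy]dodecan-2-yl radical | C[C](O[Si](CC)(CC)CC)CCCCCCCCCCc1ccccc1 | intermediate
11 | triethyl{[12-phenyl-2-(triethylsilyloxy)dodecan-2-yl]peroxy}silane (racemic) | CC(OO[Si](CC)(CC)CC)(O[Si](CC)(CC)CC)CCCCCCCCCCc1ccccc1 | intermediate
12 | methyl 3-methylbut-3-enoate | C=C(C)CC(=O)OC | starting material
13 | (12-phenyldodecan-2-ylidene)[(triethylsilyl)oxy]oxonium (peroxycarbenium ion) | CC(=[O+]O[Si](CC)(CC)CC)CCCCCCCCCCc1ccccc1 | intermediate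
14 | methyl 2-[(3R*,5S*)-3,5-dimethyl-5-(10-phenyldecyl)-1,2-dioxolan-3-yl]acetate (racemic trans ester; SMILES shows the 3R,5S enantiomer) | C[C@]1(CCCCCCCCCCc2ccccc2)C[C@](C)(CC(=O)OC)OO1 | intermediate
15 | andavadoic acid, 2-[(3R,5S)-3,5-dimethyl-5-(10-phenyldecyl)-1,2-dioxolan-3-yl]acetic acid | C[C@]1(CCCCCCCCCCc2ccccc2)C[C@](C)(CC(=O)O)OO1 | target

**Step count and risks**

Total: 6 steps. Longest linear sequence: 6 steps (1 → 4 → 7 → 9 → 11 → 14 → 15); 2, 5 and 12 enter as purchased partners.

The three steps most likely to fail are steps 4, 5 and 6.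

Step 4. The silyl enol ether 9 may desilylate under the peroxidation, or in step 5 the silylperoxy group rather than the siloxy group may leave. The fallback sets out from 7 and uses a methyl enol ether, whose peroxyketal has an unambiguous leaving group. Trimethyl orthoformate, MeOH and catalytic TsOH give 2,2-dimethoxy-12-phenyldodecane F1. Me3SiOTf and iPr2NEt eliminate methanol to give 2-methoxy-12-phenyldodec-1-ene F2. The same Co(thd)2/O2/Et3SiH radical peroxidation then gives triethyl[(2-methoxy-12-phenyldodecan-2-yl)peroxy]silane F3. SnCl4 ionises its methoxy group to the same ion 13, and annulation with 12 returns to the route at 14.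

Step 5 (the most exposed). The ester-bearing alkene 12 is a weak π-nucleophile and its carbonyl can tie up the Lewis acid, ion 13 can undergo a Criegee-type 1,2-shift, and the adduct cation can lose a proton instead of closing the ring. The fallback sets out from 11 and separates C–C bond formation from ring closure. Commercial methyl 3-methylbut-2-enoate is converted (LiN(iPr)2, Me3SiCl, THF, −78 °C) into [(1-methoxy-3-methylbuta-1,3-dien-1-yl)oxy]trimethylsilane F4. This much stronger nucleophile attacks 13 through its γ-carbon (vinylogous Mukaiyama addition, SnCl4, CH2Cl2, −78 °C) to give methyl (E)-3,5-dimethyl-15-phenyl-5-[(triethylsilyl)peroxy]pentadec-2-enoate F5. Bu4NF/AcOH frees methyl (E)-5-hydroperoxy-3,5-dimethyl-15-phenylpentadec-2-enoate F6. Et2NH in CF3CH2OH then closes the ring by 5-exo oxa-Michael addition, rejoining the route at 14 (again together with its cis diastereomer, removed by chromatography).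

Step 6. The esterase may show low or opposite selectivity on this lipophilic peroxide ester. The fallback sets out from 14 and replaces the enzymatic resolution by a covalent one. LiOH in THF/H2O at 0 °C gives the racemic trans acid 2-[(3R*,5S*)-3,5-dimethyl-5-(10-phenyldecyl)-1,2-dioxolan-3-yl]acetic acid F7. Activation with pivaloyl chloride/Et3N and acylation of (S)-4-benzyloxazolidin-2-one (deprotonated with n-BuLi) gives two diastereomeric imides, which are separated on silica. The imide (S)-4-benzyl-3-{2-[(3R,5S)-3,5-dimethyl-5-(10-phenyldecyl)-1,2-dioxolan-3-yl]acetyl}oxazolidin-2-one F8 is cleaved with LiOH/H2O2 (peroxide-compatible) and comes back to the route at 15.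

**Further compounds**

F1 | step 4 | 2,2-dimethoxy-12-phenyldodecane | COC(C)(OC)CCCCCCCCCCc1ccccc1
F2 | step 4 | 2-methoxy-12-phenyldodec-1-ene | C=C(OC)CCCCCCCCCCc1ccccc1
F3 | step 4 | triethyl[(2-methoxy-12-phenyldodecan-2-yl)peroxy]silane (racemic) | COC(C)(OO[Si](CC)(CC)CC)CCCCCCCCCCc1ccccc1
F4 | step 5 | [(1-methoxy-3-methylbuta-1,3-dien-1-yl)oxy]trimethylsilane | C=C(C)C=C(OC)O[Si](C)(C)C
F5 | step 5 | methyl (E)-3,5-dimethyl-15-phenyl-5-[(triethylsilyl)peroxy]pentadec-2-enoate (racemic) | COC(=O)/C=C(\C)CC(C)(OO[Si](CC)(CC)CC)CCCCCCCCCCc1ccccc1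
F6 | step 5 | methyl (E)-5-hydroperoxy-3,5-dimethyl-15-phenylpentadec-2-enoate (racemic) | COC(=O)/C=C(\C)CC(C)(OO)CCCCCCCCCCc1ccccc1
F7 | step 6 | 2-[(3R*,5S*)-3,5-dimethyl-5-(10-phenyldecyl)-1,2-dioxolan-3-yl]acetic acid (racemic; SMILES shows one enantiomer) | C[C@]1(CCCCCCCCCCc2ccccc2)C[C@](C)(CC(=O)O)OO1
F8 | step 6 | (S)-4-benzyl-3-{2-[(3R,5S)-3,5-dimethyl-5-(10-phenyldecyl)-1,2-dioxolan-3-yl]acetyl}oxazolidin-2-one | C[C@]1(CCCCCCCCCCc2ccccc2)C[C@](C)(CC(=O)N2[C@@H](Cc3ccccc3)COC2=O)OO1
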